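At early times in the elm run I read 14 % of ring with 68 % of starting material left, which is 0.438 of what had reacted, and at 5.00 h that fraction stood at 0.506. So I carried the ring share at matched conversion, ring over the fraction of the charge reacted, read where a flask ends up.

| flask | starting material | protic impurity | temperature | remark | time |
|---|---|---|---|---|---|
| elm | 0.35 M | 0.125 M | 5 °C | run made earlier |  |
| larch | 0.55 M | 0.125 M | 16 °C | run made earlier |  |
| ash | 0.25 M | 0.19 M | 5 °C | run made earlier |  |
| north | 0.25 M | 0.125 M | 0 °C |  | 10 h |
| south-east | 0.25 M | 0.125 M | 20 °C |  | 10 h |

| run | time / h | open dimer / % | starting material / % | open trimer / % | ring / % |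
|---|---|---|---|---|---|
| elm | 1.00 | 7 | 68 | 5 | 14 |
| elm | 2.50 | 13 | 41 | 10 | 27 |
| elm | 3.00 | 8 | 36 | 14 | 32 |
| elm | 5.00 | 7 | 17 | 18 | 42 |
| elm | 6.00 | 7 | 13 | 20 | 44 |
| elm | 8.00 | 11 | 7 | 19 | 53 |
| larch | 0.417 | 8 | 54 | 9 | 21 |
| larch | 1.00 | 7 | 24 | 14 | 42 |
| larch | 1.33 | 10 | 19 | 17 | 50 |
| larch | 2.50 | 2 | 3 | 25 | 59 |
| larch | 4.00 | 3 | 0 | 24 | 62 |
| ash | 1.50 | 10 | 57 | 6 | 19 |
| ash | 3.00 | 7 | 36 | 6 | 33 |
| ash | 5.00 | 8 | 18 | 10 | 39 |
| ash | 6.00 | 8 | 15 | 10 | 44 |
| ash | 8.00 | 7 | 9 | 12 | 47 |

(each reading ± 2 percentage points)

- a species is counted by the starting material in it: one open dimer counts as two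
- a species is counted by the starting material in it: one open trimer counts as three
- amounts and yields of ring count crystals too
- given per volume of solution although it is solid: crystals
- steps under discussion: starting material + open dimer -> open trimer; starting material -> ring; crystals <-> ring; 2 starting material -> open dimer; starting material + protic impurity -> quenched substrate

- which of these there is most of at the end, counted by the starting material in it, north (starting material / open dimer / open trimer / ring)
- which of these there is most of at the end, counted by the starting material in it, south-east (starting material / open dimer / open trimer / ring)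
- final amount of the leader among these, as a percentage of the starting material charged, in north
- final amount of the leader among these, as a percentage of the starting material charged, in south-east

1. Time. By hand, a longer run means a larger fraction reacted. Starting material fell nearly first order, at 0.332 h⁻¹ in elm and 0.301 h⁻¹ in ash, and at 1.43 h⁻¹ in larch. Scaling between elm and larch gave 0.171 h⁻¹ for north, so I reckoned 18.0 % left at the end. For south-east it gave 2.42 h⁻¹, a lifetime of 0.413 h, far shorter than the run.

2. Starting material. By hand, the open dimer and open trimer steps take two partners and the ring step one, so the selectivity factor should favour ring as the fraction left falls. The drift in elm reads that way.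

3. Protic impurity. By hand, it takes starting material beside ring. At 5.00 h ash, with 0.760 equivalents, read a share of 0.476, lower than elm's with 0.357. Ash also had the smaller charge, so the two runs differ in more than the impurity. North has 0.500, between them.

4. Temperature. By hand, I could not sign it. Larch read 0.553 at 1.00 h, higher than elm's despite its larger charge, so I took warming to raise the share.

5. Reckoning. My reckoned conversion for north matches those ash and elm readings, so I put its ring at 39.0 % to 41.5 %, and I expected its cold to favour the low end. I expected south-east to react out, and I took larch's last reading, a share of 0.620, as a rough figure for it; south-east's smaller charge and warmer bath pointed higher, and its 0.500 equivalents of protic impurity against larch's 0.227 pointed lower. The forecast named ring in both flasks, at 48 % in north, on the ground that “Ring is about 58–60% of consumed material at 0–5 °C”, and at 69 % in south-east, and my north figure stood lower.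

6. North gave 40.0 % of ring and south-east 74.8 %, with ring leading in each.

    starting material + open dimer → open trimer (k = 1.20 M⁻¹ h⁻¹, Ea = 67.0 kJ mol⁻¹)
    starting material → ring (k = 0.0860 h⁻¹, Ea = 92.0 kJ mol⁻¹)
    crystals ⇌ ring, rate k3*(cs3 - [ring]) while solid is left; crystals form when [ring] > cs3 (solubility = 9.10 mM, k = 4.30 h⁻¹)
    2 starting material → open dimer (k = 0.140 M⁻¹ h⁻¹, Ea = 52.0 kJ mol⁻¹)
    starting material + protic impurity → quenched substrate (k = 0.360 M⁻¹ h⁻¹, Ea = 63.0 kJ mol⁻¹)
    (constants at 0 °C)

North still held 19.1 % of starting material at the end, so its ring share came to 0.494, between ash's 0.476 and elm's 0.506. In the flask like south-east but run at −5 °C, 37.4 % of starting material stayed and ring reached 25.1 %, a share of 0.401.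

Readings and results were generated by integration with constants of no real substance; noise was put on by code.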